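**Plan**

Retrosynthesis: the silyl ether comes off last and the 4Z alkene is traced to its strained 4E isomer; C5–H is traced to an enol triflate; the dihydropyran is cut at O–C10 and C1–C1′ (hetero-Diels–Alder) and at C1′=C(aryl) (Knoevenagel), leaving 2,4-diformylphloroglucinol, isovaleraldehyde and a ten-membered E,E-diene.
Enabling feature: the ten-membered ring is a hedycaryol whose C1=C10 and C4=C5 alkenes are 1,5-related through the C2–C3 bond; cutting C2–C3 while joining C5 to C10 (retro-oxy-Cope, oxygen on C5) contracts it to the cyclohexane of (−)-elemol with all fifteen carbons and C7 in place.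
Forward: the benzene ring is bought; the isopropenyl group of elemol is cut down to acetyl, hydroxylated at C5 and rebuilt; the cyclohexane is expanded by four atoms to the ten-membered ring (anionic oxy-Cope, enolate trapped as triflate); the dihydropyran closes last by cycloaddition across C1=C10.
Stereochemistry: C7 is that of elemol; C5 and C10 of elemol only hold vinyl and isopropenyl trans-diequatorial so that the chair shift gives the E alkene and the ring-trans enolate; C10, C1 and C1′ arise in the cycloaddition (outer face of the E alkene, E-quinone methide); the Z geometry is set by a final strain-releasing isomerisation.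

Key step: step 6

Assumption: commercial (−)-elemol is the natural (1R,3S,4S) enantiomer drawn as 1, whose carbinol-bearing ring carbon has the configuration required at C7 of the target.
Locants: germacrane numbering throughout (C10 = O-bearing quaternary carbon, C1 = ring-fusion CH, C1′ = benzylic CH, C4 = methyl-bearing alkene carbon, C7 = CH carrying the CMe2O group); in the elemanes the vinyl group sits on C10 and the isopropenyl group on C5. In the target C7 is R, C10 R, C1 S, C1′ S.

**Route**

Step 1
Reactants: 1 (−)-elemol
Product: 2 elemol triethylsilyl ether
Conditions: TESOTf, 2,6-lutidine, CH2Cl2, −78 to 0 °C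
Reagents that add atoms: triethylsilyl trifluoromethanesulfonate, CC[Si](CC)(CC)OS(=O)(=O)C(F)(F)F
Why: Silylation of a hindered tertiary alcohol with a silyl triflate and a non-nucleophilic base is routine and removes the only acidic proton, so that the later base steps address a single oxygen.

Step 2
Reactants: 2 elemol triethylsilyl ether
Product: 3 isopropenyl epoxide of 2 (both epimers at the oxirane carbon)
Conditions: mCPBA (1.05 equiv), CH2Cl2, −10 to 0 °C
Reagents that add atoms: meta-chloroperoxybenzoic acid, O=C(OO)c1cccc(Cl)c1
Why: Prilezhaev epoxidation should pick the more electron-rich 1,1-disubstituted isopropenyl alkene over the monosubstituted vinyl group, and the configuration of the new oxirane carbon does not matter because that carbon becomes a carbonyl carbon in step 3.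

Step 3
Reactants: 3 isopropenyl epoxide
Product: 5 methyl ketone (acetyl at C5), via vicinal diol 4 (not isolated)
Conditions: H5IO6, THF–H2O, 0 °C
Reagents that add atoms: water, O
Why: Periodic acid opens the terminal epoxide to the 1,2-diol and cleaves it in the same flask (Malaprade glycol cleavage), excising the CH2 carbon under conditions cold and brief enough for the tertiary silyl ether and inert towards the vinyl group.

Step 4
Reactants: 5 methyl ketone
Product: 7 alpha-ketol (axial OH and equatorial acetyl at C5), via tertiary hydroperoxide 6 (not isolated)
Conditions: O2 (1 atm), t-BuOK, P(OEt)3, DMF–t-BuOH, −25 °C; then AcOH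
Reagents that add atoms: dioxygen, O=O
Why: Enolate autoxidation with in situ phosphite reduction of the hydroperoxide: under equilibrating alkoxide conditions the more substituted C5 enolate captures oxygen, as established for 20-oxopregnanes (methyl ketone on a ring methine next to a quaternary carbon), and oxygen should enter axially on the face opposite the axial C10 methyl, leaving acetyl equatorial and trans to vinyl.

Step 5
Reactants: 7 alpha-ketol
Product: 8 5-hydroxyelemol triethylsilyl ether (OH axial; vinyl and isopropenyl trans-diequatorial)
Conditions: Ph3PCH3Br, t-BuOK (excess ylide), THF, 0 to 45 °C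
Reagents that add atoms: methyltriphenylphosphonium bromide (as its ylide, made in the flask), C[P+](c1ccccc1)(c1ccccc1)c1ccccc1.[Br-]
Why: Wittig methylenation with excess salt-free ylide should tolerate the tertiary alpha-alkoxide (an alpha-ketol ring expansion of a cyclohexane is uphill) and rebuilds the isopropenyl group without touching the C5 stereocentre.

Step 6
Reactants: 8 5-hydroxyelemol triethylsilyl ether
Product: 11 5-triflyloxyhedycaryol triethylsilyl ether, via potassium alkoxide 9 (not isolated), via potassium dienolate 10 (not isolated)
Conditions: KH, 18-crown-6, THF, 0 °C to rt; then PhNTf2, −78 to 0 °C; isolation below 30 °C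
Reagents that add atoms: N-phenylbis(trifluoromethanesulfonimide), O=S(=O)(N(c1ccccc1)S(=O)(=O)C(F)(F)F)C(F)(F)F
Why: Deprotonation gives the C5 alkoxide, whose 3-oxido-1,5-diene (C2=C1–C10–C5(O−)–C4=C3) undergoes an alkoxide-accelerated 3,3-sigmatropic shift in which C2–C3 forms between the vinyl and isopropenyl termini and the ring bond C5–C10 breaks, after which the enolate is sulfonylated on oxygen. The closest known reaction type is the anionic oxy-Cope ring expansion of trans-1,2-dialkenylcyclohexanols to (E)-cyclodec-5-enone enolates with O-trapping. The ten-membered carbocycle is not closed end to end but arises by four-atom ring expansion of the cyclohexane through a six-membered chair transition state. No stereocentre is created (C5 and C10 become trigonal, C7 is untouched); the two stereogenic double bonds are set by the chair, in which the ring bonds C10–C9 and C5–C6 are both equatorial, giving the E C1=C10 alkene and the ring-trans C4=C5 enolate. The step needs chair over boat geometry and O- over C-sulfonylation: the first is secured by the trans-diequatorial vinyl and isopropenyl groups of 8, locked by the equatorial C7 substituent with the alkoxide and C10 methyl axial, the second by the hard triflimide acting on a crown-ether-separated tetrasubstituted potassium enolate. Irreversible enolate formation drives a ring expansion that is uphill for the neutral elemol–hedycaryol pair, and the triflate makes C4=C5 tetrasubstituted and electron-poor, so it should neither take part in transannular cationic cyclisation nor compete as a dienophile in step 8.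

Step 7
Reactants: 12 phloroglucinol
Product: 14 2,4-diformylphloroglucinol, via bis-iminium dichloride 13 (not isolated)
Conditions: POCl3 (2.2 equiv), DMF, EtOAc, 0 °C to rt; then H2O, rt
Reagents that add atoms: N,N-dimethylformamide, CN(C)C=O; water, O
Why: Double Vilsmeier–Haack formylation of the strongly activated arene with two equivalents of the chloroiminium reagent should stop at the bis-iminium stage, since each iminium group deactivates the ring until hydrolysis.

Step 8
Reactants: 11 5-triflyloxyhedycaryol triethylsilyl ether; 14 2,4-diformylphloroglucinol; 15 isovaleraldehyde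
Product: 17 chroman cycloadduct retaining the ring-trans enol triflate, via o-quinone methide 16 (not isolated)
Conditions: 14 (3 equiv), 15 (3 equiv, slow addition), ethylenediammonium diacetate (30 mol %), MeCN–CH2Cl2, 4 Å MS, 35 °C, dark
Reagents that add atoms: none
Why: Knoevenagel condensation at the single free ring CH of 14 gives the transient quinone methide 16, which the only nucleophilic alkene of 11 (the strained E C1=C10) should intercept in an inverse-electron-demand hetero-Diels–Alder reaction with O on the more substituted C10 and the benzylic carbon on C1; suprafacial addition to the E alkene gives the trans ring fusion, attack on the outer face of the crown conformer left by the chair shift (C7 group equatorial, oxygen entering C10 opposite the broken C5–C10 bond) sets C10 and C1 relative to C7, and the E-quinone methide with C1–H rather than C2 under the heterodiene places isobutyl anti to C2, any benzylic epimer being removed by chromatography.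

Step 9
Reactants: 17 chroman cycloadduct
Product: 18 (4E)-alkene triethylsilyl ether
Conditions: Pd(OAc)2 (10 mol %), PPh3 (20 mol %), HCO2H, Et3N, DMF, 60 °C
Reagents that add atoms: none
Why: Palladium-catalysed formate reduction of an enol triflate (oxidative addition to zerovalent palladium, decarboxylation of formate to the hydride, reductive elimination) replaces OTf by H with retention of geometry and tolerates aryl aldehydes, phenols and the silyl ether, and heating is safe here because the 1,5-diene needed for a Cope shift no longer exists.

Step 10
Reactants: 18 (4E)-alkene triethylsilyl ether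
Product: 19 (4Z)-alkene triethylsilyl ether
Conditions: PhSSPh (20 mol %), violet LED (about 400 nm), degassed benzene, rt
Reagents that add atoms: none
Why: Reversible addition and loss of phenylthiyl radicals (radical-chain E/Z isomerisation, as used on trans-cycloalkene terpenes) should equilibrate the trisubstituted alkene towards the less strained cis-cyclodecene geometry without touching any stereocentre.

Step 11
Reactants: 19 (4Z)-alkene triethylsilyl ether
Product: 20 target CNP0570248.1
Conditions: HF·pyridine, pyridine, THF, 0 °C to rt
Reagents that add atoms: none
Why: Buffered fluoride desilylation should cleave the tertiary triethylsilyl ether without ionising the tertiary aryl ether at C10 or disturbing the hydrogen-bonded formyl phenols.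

**Compound list**

1 | (−)-elemol, 2-[(1R,3S,4S)-4-ethenyl-4-methyl-3-(prop-1-en-2-yl)cyclohexyl]propan-2-ol | C=C[C@]1(C)CC[C@H](C[C@H]1C(C)=C)C(C)(C)O | starting material
2 | elemol triethylsilyl ether | C=C[C@]1(C)CC[C@H](C[C@H]1C(C)=C)C(C)(C)O[Si](CC)(CC)CC | intermediate
3 | epoxide of 2 (2-methyloxiran-2-yl at C5, both epimers at the oxirane carbon) | C=C[C@]1(C)CC[C@H](C[C@H]1C2(C)CO2)C(C)(C)O[Si](CC)(CC)CC | intermediate
4 | vicinal diol (1,2-dihydroxypropan-2-yl at C5) | C=C[C@]1(C)CC[C@H](C[C@H]1C(C)(O)CO)C(C)(C)O[Si](CC)(CC)CC | intermediate (not isolated)
5 | methyl ketone (acetyl at C5, trans to vinyl, C5–H retained) | C=C[C@]1(C)CC[C@H](C[C@H]1C(C)=O)C(C)(C)O[Si](CC)(CC)CC | intermediate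
6 | tertiary hydroperoxide (OOH axial at C5, trans to the C10 methyl) | C=C[C@]1(C)CC[C@H](C[C@@]1(OO)C(C)=O)C(C)(C)O[Si](CC)(CC)CC | intermediate (not isolated)
7 | alpha-ketol (OH axial at C5, acetyl equatorial and trans to vinyl) | C=C[C@]1(C)CC[C@H](C[C@@]1(O)C(C)=O)C(C)(C)O[Si](CC)(CC)CC | intermediate
8 | 5-hydroxyelemol triethylsilyl ether (OH axial; vinyl and isopropenyl trans-diequatorial) | C=C[C@]1(C)CC[C@H](C[C@@]1(O)C(C)=C)C(C)(C)O[Si](CC)(CC)CC | intermediate
9 | potassium alkoxide of 8 | C=C[C@]1(C)CC[C@H](C[C@@]1([O-])C(C)=C)C(C)(C)O[Si](CC)(CC)CC.[K+] | intermediate (not isolated)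
10 | potassium cyclodeca-1(10),4-dien-5-olate (C1=C10 E, C4=C5 ring-trans, C7 carrying CMe2OSiEt3) | C/C1=C\CC/C(C)=C([O-])/C[C@H](C(C)(C)O[Si](CC)(CC)CC)CC1.[K+] | intermediate (not isolated)
11 | 5-triflyloxyhedycaryol triethylsilyl ether (C1=C10 E, ring-trans C4=C5 enol triflate) | C/C1=C\CC/C(C)=C(OS(=O)(=O)C(F)(F)F)/C[C@H](C(C)(C)O[Si](CC)(CC)CC)CC1 | intermediate
12 | phloroglucinol | Oc1cc(O)cc(O)c1 | starting material
13 | bis(dimethyliminium) dichloride of 14 | C[N+](C)=Cc1c(O)cc(O)c(C=[N+](C)C)c1O.[Cl-].[Cl-] | intermediate (not isolated)
14 | 2,4-diformylphloroglucinol | O=Cc1c(O)cc(O)c(C=O)c1O | intermediate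
15 | isovaleraldehyde | CC(C)CC=O | starting material
16 | isobutyl o-quinone methide (exocyclic alkene E, isobutyl anti to the ring carbonyl) | CC(C)C/C=C1/C(=O)C(C=O)=C(O)C(C=O)=C1O | intermediate (not isolated)
17 | chroman cycloadduct (trans-fused dihydropyran O–C10/C1–C1′, isobutyl anti to C2, ring-trans enol triflate, silyl ether) | C/C1=C(OS(=O)(=O)C(F)(F)F)\C[C@H](C(C)(C)O[Si](CC)(CC)CC)CC[C@@]2(C)Oc3c(C=O)c(O)c(C=O)c(O)c3[C@@H](CC(C)C)[C@@H]2CC1 | intermediate
18 | (4E)-alkene triethylsilyl ether | C/C1=C\C[C@H](C(C)(C)O[Si](CC)(CC)CC)CC[C@@]2(C)Oc3c(C=O)c(O)c(C=O)c(O)c3[C@@H](CC(C)C)[C@@H]2CC1 | intermediate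
19 | (4Z)-alkene triethylsilyl ether | C/C1=C/C[C@H](C(C)(C)O[Si](CC)(CC)CC)CC[C@@]2(C)Oc3c(C=O)c(O)c(C=O)c(O)c3[C@@H](CC(C)C)[C@@H]2CC1 | intermediate
20 | CNP0570248.1 | C/C1=C/C[C@H](C(C)(C)O)CC[C@@]2(C)Oc3c(C=O)c(O)c(C=O)c(O)c3[C@@H](CC(C)C)[C@@H]2CC1 | target

**Step count and risks**

Total step count: 11. Longest linear sequence: 10 steps (steps 1–6 and 8–11, from 1 to 20).

Steps most likely to fail:

Step 8. The condensation may be too slow at the temperature ceiling that the Cope-labile diene imposes. The quinone methide may also add to the wrong alkene face through a minor ring conformer, or with poor discrimination at the benzylic carbon. The fallback separates quinone methide formation from the condensation. It sets out from 14: reductive alkylation with 15 (Hantzsch ester, L-proline cat., CH2Cl2, rt) should give 2,4-diformyl-6-(3-methylbutyl)phloroglucinol F1. DDQ in nitromethane at −20 to 0 °C then removes a benzylic hydride from it and releases the same quinone methide 16 in the presence of triflate 11, so the cycloaddition runs cold, where conformer and orientation control are best. The route is rejoined at 17.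

Step 10. The radical chain may stall at a mixture of isomers, thiyl radicals may abstract the formyl hydrogens, or the acylphloroglucinol chromophore may degrade under irradiation. The fallback is a dark, non-radical equilibration of 18 with PdCl2(MeCN)2 (divalent palladium, 5–10 mol %) in CH2Cl2 at rt, which isomerises alkenes through reversible metal addition and elimination. It sets out from 18, comes back at 19 and makes no new compound (F0).

Step 4. Deprotonation may occur on the methyl side, followed by over-oxidation or C–C cleavage of the hydroperoxide, or oxygen may arrive on the wrong face of the enolate. The fallback separates enolisation from oxygenation and sets out from 5. Thermodynamic silylation (TMSCl, NaI, Et3N, MeCN, rt) should give the tetrasubstituted trimethylsilyl enol ether F2, from which the regioisomer can be removed and recycled. Rubottom oxidation (mCPBA, NaHCO3, CH2Cl2, −20 °C; the enol ether reacts far faster than the vinyl group) gives the alpha-trimethylsilyloxy ketone F3. Selective cleavage of the trimethylsilyl group (K2CO3, MeOH, 0 °C) returns the route at 7.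

Further compounds
F1 | step 8 | 2,4-diformyl-6-(3-methylbutyl)phloroglucinol | CC(C)CCc1c(O)c(C=O)c(O)c(C=O)c1O
F0 | step 10 | none | none
F2 | step 4 | trimethylsilyl enol ether of ketone 5 (C5=C4 enol ether, geometry undefined) | C=C[C@]1(C)CC[C@H](CC1=C(C)O[Si](C)(C)C)C(C)(C)O[Si](CC)(CC)CC
F3 | step 4 | alpha-trimethylsilyloxy ketone (trimethylsilyl ether of 7) | C=C[C@]1(C)CC[C@H](C[C@@]1(O[Si](C)(C)C)C(C)=O)C(C)(C)O[Si](CC)(CC)CC
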